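**Retrosynthetic overview**
1. The target 21 comes from its bis-silyl ether 20 by fluoride desilylation. The 2H-pyran is the last ring formed, by oxa-6π electrocyclisation of dienone 19, made by dehydrating aldol 17.
2. Key C–C bond: intermolecular aldol addition of the lithium enolate of dibenzoxepinone 14 (at C11) to 3-methylbut-2-enal 15.
3. The prenyl group comes from an allyl group (cross-metathesis), the allyl from an aryl bromide (Stille). The bromine is carried from step 1, so its position is never in doubt.
4. The oxepinone ring is the first ring formed, by intramolecular Friedel–Crafts acylation of arylacetic acid 7, itself from acetophenone 5 by Willgerodt–Kindler homologation.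
5. Diaryl ether 5 comes from SNAr of 3-methoxyphenol 4 on fluoroketone 3, made by Friedel–Crafts acetylation of 2-bromo-5-fluoroanisole 1. Both benzene rings are bought.

Assumption: the target SMILES has no stereocentre and no stereodefined acyclic double bond, so the target is achiral and no enantiocontrol is needed.

**Route**

Step 1
Reactants: 1 2-bromo-5-fluoroanisole; 2 acetyl chloride
Product: 3 1-(5-bromo-2-fluoro-4-methoxyphenyl)ethan-1-one
Conditions: AlCl3 (1.3 equiv), CH2Cl2, 0 °C to rt
Reagents that add atoms: none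
Why: Friedel–Crafts acylation goes para to the methoxy group (the only strongly activated, unhindered site), which puts the acetyl ortho to fluorine and meta to bromine; no stereocentre is formed.

Step 2
Reactants: 3 1-(5-bromo-2-fluoro-4-methoxyphenyl)ethan-1-one; 4 3-methoxyphenol
Product: 5 1-[5-bromo-4-methoxy-2-(3-methoxyphenoxy)phenyl]ethan-1-one
Conditions: K2CO3 (2 equiv), DMSO, 110 °C
Reagents that add atoms: none
Why: Nucleophilic aromatic substitution (SNAr), in which the ortho-acetyl group activates the C–F bond towards the phenoxide while the unactivated C–Br and C–OMe bonds stay intact; no stereocentre is formed.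

Step 3
Reactants: 5 1-[5-bromo-4-methoxy-2-(3-methoxyphenoxy)phenyl]ethan-1-one
Product: 6 2-[5-bromo-4-methoxy-2-(3-methoxyphenoxy)phenyl]-1-(morpholin-4-yl)ethane-1-thione
Conditions: S8, morpholine (neat), 130 °C
Reagents that add atoms: sulfur, S1SSSSSSS1; morpholine, C1COCCN1
Why: The Willgerodt–Kindler reaction moves the oxidised carbon to the chain terminus, turning ArCOCH3 into ArCH2C(=S)N(morpholine) without touching the aryl bromide or the ethers; no stereocentre is formed.

Step 4
Reactants: 6 2-[5-bromo-4-methoxy-2-(3-methoxyphenoxy)phenyl]-1-(morpholin-4-yl)ethane-1-thione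
Product: 7 2-[5-bromo-4-methoxy-2-(3-methoxyphenoxy)phenyl]acetic acid
Conditions: KOH, EtOH/H2O, reflux; then aq. HCl to pH 1
Reagents that add atoms: potassium hydroxide, [K+].[OH-]; water, O
Why: Basic thioamide hydrolysis is driven by irreversible loss of hydrosulfide and morpholine, and acidification liberates the arylacetic acid; no stereocentre is formed.

Step 5
Reactants: 7 2-[5-bromo-4-methoxy-2-(3-methoxyphenoxy)phenyl]acetic acid
Product: 8 2-bromo-3,7-dimethoxydibenzo[b,f]oxepin-10(11H)-one
Conditions: Eaton's reagent (P2O5 in MeSO3H) as solvent, 45 °C, dilute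
Reagents that add atoms: none
Why: Intramolecular Friedel–Crafts acylation, in which the acylium ion attacks ring B para to its methoxy group and ortho to the ether oxygen to close the seven-membered ketone, ring A being blocked by bromine at its reactive position; no stereocentre is formed.

Step 6
Reactants: 8 2-bromo-3,7-dimethoxydibenzo[b,f]oxepin-10(11H)-one
Product: 9 2-bromo-3,7-dihydroxydibenzo[b,f]oxepin-10(11H)-one
Conditions: BBr3 (5 equiv), CH2Cl2, –78 °C to rt; then H2O
Reagents that add atoms: none
Why: BBr3 ether cleavage (Lewis acid-assisted SN2 demethylation by bromide) frees both phenols while the diaryl ether, ketone and aryl bromide persist, and it is done here because no later olefin-bearing intermediate would survive it; no stereocentre is formed.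

Step 7
Reactants: 9 2-bromo-3,7-dihydroxydibenzo[b,f]oxepin-10(11H)-one
Product: 10 2-bromo-3,7-bis(triisopropylsilyloxy)dibenzo[b,f]oxepin-10(11H)-one
Conditions: TIPSCl (2.5 equiv), imidazole (5 equiv), DMF, rt to 40 °C
Reagents that add atoms: chlorotriisopropylsilane (TIPSCl), CC(C)[Si](Cl)(C(C)C)C(C)C
Why: Imidazole-mediated O-silylation gives bulky aryl silyl ethers that withstand the coupling, metathesis and enolate steps yet fall to fluoride at the end; no stereocentre is formed.

Step 8
Reactants: 10 2-bromo-3,7-bis(triisopropylsilyloxy)dibenzo[b,f]oxepin-10(11H)-one; 11 allyltributylstannane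
Product: 12 2-allyl-3,7-bis(triisopropylsilyloxy)dibenzo[b,f]oxepin-10(11H)-one
Conditions: Pd(PPh3)4 (5 mol %), toluene (degassed), 105 °C
Reagents that add atoms: none
Why: Stille cross-coupling (oxidative addition of zerovalent palladium into C–Br, transmetalation from tin, reductive elimination) puts the allyl group exactly where the bromine was under neutral conditions that spare the silyl ethers and the enolisable ketone; no stereocentre is formed.

Step 9
Reactants: 12 2-allyl-3,7-bis(triisopropylsilyloxy)dibenzo[b,f]oxepin-10(11H)-one; 13 2-methylbut-2-ene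
Product: 14 2-(3-methylbut-2-en-1-yl)-3,7-bis(triisopropylsilyloxy)dibenzo[b,f]oxepin-10(11H)-one
Conditions: second-generation Grubbs catalyst RuCl2(=CHPh)(PCy3)(H2IMes) (5 mol %), 2-methylbut-2-ene (large excess), CH2Cl2, 35 °C, sealed tube
Reagents that add atoms: none
Why: Olefin cross-metathesis with excess 2-methylbut-2-ene converts the terminal allyl group into the prenyl group, driven by loss of propene, and the new olefin has two identical methyl groups so no stereo element arises.

Step 10
Reactants: 14 2-(3-methylbut-2-en-1-yl)-3,7-bis(triisopropylsilyloxy)dibenzo[b,f]oxepin-10(11H)-one; 15 3-methylbut-2-enal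
Product: 17 11-(1-hydroxy-3-methylbut-2-en-1-yl)-2-(3-methylbut-2-en-1-yl)-3,7-bis(triisopropylsilyloxy)dibenzo[b,f]oxepin-10(11H)-one (racemic mixture of diastereomers), via lithium enolate 16 (not isolated)
Conditions: LiN(SiMe3)2 (1.1 equiv, commercial 1 M in THF), THF, –78 °C; then 15 (1.5 equiv), –78 °C; AcOH quench at –78 °C
Reagents that add atoms: LiN(SiMe3)2, [Li+].C[Si](C)(C)[N-][Si](C)(C)C (its lithium stays in 16 only)
Why: Directed aldol addition, in which the ketone has one highly acidic enolisable position (C11, between the carbonyl and ring A) so a single enolate forms and adds 1,2 to the enal, with a cold acidic quench to prevent retro-aldol; two stereocentres form without control and both are erased in step 11.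

Step 11
Reactants: 17 11-(1-hydroxy-3-methylbut-2-en-1-yl)-2-(3-methylbut-2-en-1-yl)-3,7-bis(triisopropylsilyloxy)dibenzo[b,f]oxepin-10(11H)-one
Product: 20 bis(triisopropylsilyl) ether of the target, via allylic mesylate 18 (not isolated), via dienone 19 (not isolated)
Conditions: MsCl (1.5 equiv), Et3N (4 equiv), THF, 0 °C to rt; then DBU (0.3 equiv), 60 °C
Reagents that add atoms: methanesulfonyl chloride, CS(=O)(=O)Cl (its atoms stay in 18 only)
Why: Mesylation and E1cB elimination give the 1-oxatriene, whose Z isomer closes by oxa-6π electrocyclisation to the gem-dimethyl 2H-pyran (favoured because the new enol-ether double bond is conjugated to both arenes), while DBU equilibrates the E and Z dienones through the trienolate; the stereocentres of 17 are destroyed and none is formed.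

Step 12
Reactants: 20 bis(triisopropylsilyl) ether of the target
Product: 21 target
Conditions: Bu4NF (2.5 equiv), AcOH (2.5 equiv), THF, 0 °C
Reagents that add atoms: none
Why: Fluoride-induced Si–O cleavage, driven by the Si–F bond strength and buffered with AcOH, frees both phenols without exposing the ortho-prenylphenol or the 2H-pyran to strong acid or base; the product is achiral, so nothing stereochemical remains to be set.

**Compound list**
1 | 2-bromo-5-fluoroanisole (1-bromo-4-fluoro-2-methoxybenzene) | COc1cc(F)ccc1Br | starting material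
2 | acetyl chloride | CC(=O)Cl | starting material
3 | 1-(5-bromo-2-fluoro-4-methoxyphenyl)ethan-1-one | CC(=O)c1cc(Br)c(OC)cc1F | intermediate
4 | 3-methoxyphenol | COc1cccc(O)c1 | starting material
5 | 1-[5-bromo-4-methoxy-2-(3-methoxyphenoxy)phenyl]ethan-1-one | CC(=O)c1cc(Br)c(OC)cc1Oc1cccc(OC)c1 | intermediate
6 | 2-[5-bromo-4-methoxy-2-(3-methoxyphenoxy)phenyl]-1-(morpholin-4-yl)ethane-1-thione | S=C(Cc1cc(Br)c(OC)cc1Oc1cccc(OC)c1)N1CCOCC1 | intermediate
7 | 2-[5-bromo-4-methoxy-2-(3-methoxyphenoxy)phenyl]acetic acid | OC(=O)Cc1cc(Br)c(OC)cc1Oc1cccc(OC)c1 | intermediate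
8 | 2-bromo-3,7-dimethoxydibenzo[b,f]oxepin-10(11H)-one | Brc1cc2c(cc1OC)Oc1cc(OC)ccc1C(=O)C2 | intermediate
9 | 2-bromo-3,7-dihydroxydibenzo[b,f]oxepin-10(11H)-one | Brc1cc2c(cc1O)Oc1cc(O)ccc1C(=O)C2 | intermediate
10 | 2-bromo-3,7-bis(triisopropylsilyloxy)dibenzo[b,f]oxepin-10(11H)-one | Brc1cc2c(cc1O[Si](C(C)C)(C(C)C)C(C)C)Oc1cc(O[Si](C(C)C)(C(C)C)C(C)C)ccc1C(=O)C2 | intermediate
11 | allyltributylstannane | C=CC[Sn](CCCC)(CCCC)CCCC | starting material
12 | 2-allyl-3,7-bis(triisopropylsilyloxy)dibenzo[b,f]oxepin-10(11H)-one | C=CCc1cc2c(cc1O[Si](C(C)C)(C(C)C)C(C)C)Oc1cc(O[Si](C(C)C)(C(C)C)C(C)C)ccc1C(=O)C2 | intermediate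
13 | 2-methylbut-2-ene | CC=C(C)C | starting material
14 | 2-(3-methylbut-2-en-1-yl)-3,7-bis(triisopropylsilyloxy)dibenzo[b,f]oxepin-10(11H)-one | CC(C)=CCc1cc2c(cc1O[Si](C(C)C)(C(C)C)C(C)C)Oc1cc(O[Si](C(C)C)(C(C)C)C(C)C)ccc1C(=O)C2 | intermediate
15 | 3-methylbut-2-enal (prenal) | CC(C)=CC=O | starting material
16 | lithium 10-enolate of 14 (formed in the flask in step 10) | [Li+].CC(C)=CCc1cc2c(cc1O[Si](C(C)C)(C(C)C)C(C)C)Oc1cc(O[Si](C(C)C)(C(C)C)C(C)C)ccc1C([O-])=C2 | intermediate
17 | 11-(1-hydroxy-3-methylbut-2-en-1-yl)-2-(3-methylbut-2-en-1-yl)-3,7-bis(triisopropylsilyloxy)dibenzo[b,f]oxepin-10(11H)-one, racemic mixture of diastereomers, no configuration defined | CC(C)=CCc1cc2c(cc1O[Si](C(C)C)(C(C)C)C(C)C)Oc1cc(O[Si](C(C)C)(C(C)C)C(C)C)ccc1C(=O)C2C(O)C=C(C)C | intermediate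
18 | methanesulfonate of the allylic alcohol 17 (formed in the flask in step 11), stereoisomer mixture | CC(C)=CCc1cc2c(cc1O[Si](C(C)C)(C(C)C)C(C)C)Oc1cc(O[Si](C(C)C)(C(C)C)C(C)C)ccc1C(=O)C2C(OS(C)(=O)=O)C=C(C)C | intermediate
19 | 11-(3-methylbut-2-en-1-ylidene)-2-(3-methylbut-2-en-1-yl)-3,7-bis(triisopropylsilyloxy)dibenzo[b,f]oxepin-10(11H)-one (formed in the flask in step 11), E/Z mixture | CC(C)=CCc1cc2c(cc1O[Si](C(C)C)(C(C)C)C(C)C)Oc1cc(O[Si](C(C)C)(C(C)C)C(C)C)ccc1C(=O)C2=CC=C(C)C | intermediate
20 | the 3,7-bis(triisopropylsilyloxy)-2-prenyl dibenzo[b,f]oxepine whose C10=C11 bond is fused to a 2,2-dimethyl-2H-pyran (pyran oxygen on C10, pyran CH=CH on C11) | CC(C)=CCc1cc2c(cc1O[Si](C(C)C)(C(C)C)C(C)C)Oc1cc(O[Si](C(C)C)(C(C)C)C(C)C)ccc1C1=C2C=CC(C)(C)O1 | intermediate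
21 | the 3,7-dihydroxy-2-(3-methylbut-2-en-1-yl) dibenzo[b,f]oxepine whose C10=C11 bond is fused to a 2,2-dimethyl-2H-pyran (pyran oxygen on C10), achiral | CC(C)=CCc1cc2c(cc1O)Oc1cc(O)ccc1C1=C2C=CC(C)(C)O1 | target

**Totals**
Total step count: 12.
Longest linear sequence: 12 steps (1 to 21); the other starting materials are bought.

**Three steps most likely to fail, each with a fallback**

Step 3 (Willgerodt–Kindler). The crowded ortho-aryloxy ketone may react sluggishly, give tar, or lose the aryloxy group to hot morpholine. The fallback sets out from 5 and replaces the sulfur chemistry by an oxidative 1,2-aryl shift. Treating 5 with PhI(OAc)2 and H2SO4 in HC(OMe)3/MeOH at 60 °C makes the electron-rich ring A migrate and gives methyl 2-[5-bromo-4-methoxy-2-(3-methoxyphenoxy)phenyl]acetate F1. Saponification with LiOH in THF/H2O and acidification brings the route back at 7.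

Step 10 (aldol addition). The enolate is strongly stabilised, so the addition can be reversible and the adduct can undergo retro-aldol on work-up. The fallback sets out from 14 and changes the nucleophile. Me3SiOTf and Et3N in CH2Cl2 at 0 °C give 2-(3-methylbut-2-en-1-yl)-3,7-bis(triisopropylsilyloxy)-10-(trimethylsilyloxy)dibenzo[b,f]oxepine F2. A Mukaiyama aldol addition of this silyl enol ether to 15 with BF3·OEt2 in CH2Cl2 at –78 °C is made irreversible by silyl transfer and comes back to the route at 17.

Step 11 (dehydration and electrocyclisation). The elimination may give mainly the E dienone, which cannot cyclise, the allylic mesylate may be substituted, or DBU may start to remove silyl groups. The fallback sets out from 14 and bypasses 17. Prenal 15, piperidine and Ac2O in EtOAc at 85 °C preform 1-(3-methylbut-2-en-1-ylidene)piperidin-1-ium acetate F3. Adding 14 in toluene at 85–110 °C then gives a Knoevenagel condensation to dienone 19. The amine adds reversibly to 19, so the double-bond geometry equilibrates, and electrocyclisation returns the route at 20.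

**Further compounds**
F1 | step 3 | methyl 2-[5-bromo-4-methoxy-2-(3-methoxyphenoxy)phenyl]acetate | COC(=O)Cc1cc(Br)c(OC)cc1Oc1cccc(OC)c1
F2 | step 10 | 2-(3-methylbut-2-en-1-yl)-3,7-bis(triisopropylsilyloxy)-10-(trimethylsilyloxy)dibenzo[b,f]oxepine | CC(C)=CCc1cc2c(cc1O[Si](C(C)C)(C(C)C)C(C)C)Oc1cc(O[Si](C(C)C)(C(C)C)C(C)C)ccc1C(O[Si](C)(C)C)=C2
F3 | step 11 | 1-(3-methylbut-2-en-1-ylidene)piperidin-1-ium acetate | CC(C)=CC=[N+]1CCCCC1.CC(=O)[O-]
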